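**Plan**
- The retrosynthesis first removes the two O-methyl groups, then cuts the pyranone ring at C3–C4 and O1–C2, and last cuts C2–C3 between the chain carbonyl and a one-carbon ylide unit.
- The feature that allows this: the C4 carbonyl sits on C4a, which is flanked by the oxygen-bearing C5 and by C8a carrying O1. The benzenoid ring with C4 is therefore a salicylaldehyde, whose formyl C–H can be joined to C3 while C2 arrives as a ketone.
- Forward: the C14 acyl chain is joined to the ylide carbon (C2–C3). The pyranone ring is then closed onto the intact benzene ring in one pot (C3–C4, then O1–C2). The two phenols are unmasked at the end.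
- Stereochemistry: the target has no stereogenic element, so nothing needs to be set or preserved.

Key step: step 2

Remark: the target is achiral (no stereocentre, no stereogenic axis, no configurable double bond), so the question of a single enantiomer does not arise and the route needs no stereocontrol.

**Step 1**
Reactants: 1 tetradecanoyl chloride; 2 trimethylsulfoxonium iodide
Product: 4 1-(dimethyl(oxo)-λ6-sulfanylidene)pentadecan-2-one, via dimethylsulfoxonium methylide 3 (not isolated)
Conditions: 2 (3.0 equiv), KOtBu (3.0 equiv), THF, reflux; then 1 (1.0 equiv), 0 °C → rt
Reagents that add atoms: none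
Why: Corey–Chaykovsky-type acylation of dimethylsulfoxonium methylide, in which the methylide carbon attacks the acid chloride and a second equivalent of methylide deprotonates the resulting β-keto sulfoxonium salt, should give the stabilised, isolable keto ylide, the excess of methylide suppressing double acylation.

**Step 2**
Reactants: 4 1-(dimethyl(oxo)-λ6-sulfanylidene)pentadecan-2-one; 5 2-hydroxy-4,6-dimethoxybenzaldehyde
Product: 7 5,7-dimethoxy-2-tridecyl-4H-chromen-4-one, via 1,3-diketone 6 (not isolated)
Conditions: [Cp*RhCl2]2 (2.5 mol %), AgSbF6 (10 mol %), PivOH (1.0 equiv), DCE, 100 °C, N2; then TsOH·H2O (20 mol %), 80 °C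
Reagents that add atoms: none
Why: Pivalate-assisted deprotonation binds the phenoxide of 5 to cationic Cp*Rh(III) and the neighbouring formyl C–H is cleaved by concerted metalation–deprotonation to a five-membered acyl rhodacycle; ylide 4 then binds through carbon, loses dimethyl sulfoxide to give a Rh carbene, acyl migration onto the carbene carbon forms C3–C4, and protodemetalation releases 1,3-diketone 6. The closest known reaction type is the Rh(III)-catalysed aldehydic C–H acylmethylation/annulation of salicylaldehydes with sulfoxonium ylides, which gives 2-substituted chromones. The one new ring is closed by 6-exo-trig attack of the phenol oxygen on the C2 ketone (O1–C2), followed by acid-promoted loss of water, driven by formation of the aromatic 4-pyranone. No stereocentre is created. The step needs formyl C–H functionalisation in preference to arene C–H activation and to carbene O–H insertion, and phenoxide chelation secures this because only the formyl C–H leads to an unstrained five-membered metallacycle; the closure is unambiguous because 5 has a single free hydroxyl (the C6 oxygen is methylated), and the saturated chain is inert.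

**Step 3**
Reactants: 7 5,7-dimethoxy-2-tridecyl-4H-chromen-4-one
Product: 8 5,7-dihydroxy-2-tridecyl-4H-chromen-4-one
Conditions: BBr3 (6 equiv), CH2Cl2, −78 °C → rt; then MeOH, H2O
Reagents that add atoms: none
Why: Lewis-acid-mediated aryl methyl ether cleavage (BBr3 demethylation), in which boron coordinates each ether oxygen and bromide attacks the methyl group, should remove the C5 methyl quickly through chelation to the C4 carbonyl and the C7 methyl with excess reagent on warming, while the pyranone and the alkyl chain are untouched and the borate esters are hydrolysed on work-up.

**Compound list**
1 | tetradecanoyl chloride | CCCCCCCCCCCCCC(=O)Cl | starting material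
2 | trimethylsulfoxonium iodide | C[S+](C)(C)=O.[I-] | starting material
3 | dimethylsulfoxonium methylide | C=S(C)(C)=O | intermediate
4 | 1-(dimethyl(oxo)-λ6-sulfanylidene)pentadecan-2-one | CCCCCCCCCCCCCC(=O)C=S(C)(C)=O | intermediate
5 | 2-hydroxy-4,6-dimethoxybenzaldehyde | COc1cc(O)c(C=O)c(OC)c1 | starting material
6 | 1-(2-hydroxy-4,6-dimethoxyphenyl)hexadecane-1,3-dione | CCCCCCCCCCCCCC(=O)CC(=O)c1c(O)cc(OC)cc1OC | intermediate
7 | 5,7-dimethoxy-2-tridecyl-4H-chromen-4-one | CCCCCCCCCCCCCc1cc(=O)c2c(OC)cc(OC)cc2o1 | intermediate
8 | 5,7-dihydroxy-2-tridecyl-4H-chromen-4-one | CCCCCCCCCCCCCc1cc(=O)c2c(O)cc(O)cc2o1 | target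

**Total step count:** 3
**Longest linear sequence:** 3 steps (1 → 4 → 7 → 8)

**Steps most likely to fail**

Step 2. The formyl group of 5 lies between two ortho oxygen substituents on a very electron-rich ring, so C–H metalation may be slow. The rhodium carbene could then be diverted into O–H insertion at the phenol or into ylide self-coupling, and cyclodehydration of the diketone could stay incomplete. The fallback replaces the C–H acylation by a Baker–Venkataraman sequence and sets out from acid chloride 1. Purchased 2'-hydroxy-4',6'-dimethoxyacetophenone is O-acylated with 1 (pyridine, CH2Cl2) to give 2-acetyl-3,5-dimethoxyphenyl tetradecanoate F1. Treatment with KOtBu in THF should transfer the acyl group from oxygen to the acetyl enolate and give diketone 6, now isolated. Cyclodehydration with catalytic H2SO4 in acetic acid then returns to the route at 7.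

Step 3. Demethylation may stop after the chelation-assisted cleavage at C5, leaving the C7 methyl ether in place, and forcing the reagent could lead to ring bromination or decomposition. The fallback changes the protecting groups and sets out from ylide 4. Purchased 2,4,6-trihydroxybenzaldehyde is treated with MOMCl and iPr2NEt in CH2Cl2; the hydroxyl hydrogen-bonded to the formyl group should stay free, giving 2-hydroxy-4,6-bis(methoxymethoxy)benzaldehyde F2. Annulation of F2 with 4 under the Rh(III) conditions of step 2 should give 5,7-bis(methoxymethoxy)-2-tridecyl-4H-chromen-4-one F3; any acetal loss under the acidic conditions is harmless. Acetal cleavage with HCl in methanol at 50 °C then returns to the route at 8.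

Step 1. The basic methylide may deprotonate the acid chloride at its α-carbon and form a ketene that dimerises, or the ylide carbon may be acylated twice. The fallback uses a less reactive acyl donor that cannot form a ketene and sets out from 1. Quenching 1 into methanol with Et3N gives methyl tetradecanoate F4 (also purchasable). Heating F4 with methylide 3, generated from 2 and KOtBu in THF at reflux, should displace methoxide and return to the route at 4.

**Further compounds**
F1 | step 2 | 2-acetyl-3,5-dimethoxyphenyl tetradecanoate | CCCCCCCCCCCCCC(=O)Oc1cc(OC)cc(OC)c1C(C)=O
F2 | step 3 | 2-hydroxy-4,6-bis(methoxymethoxy)benzaldehyde | COCOc1cc(O)c(C=O)c(OCOC)c1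
F3 | step 3 | 5,7-bis(methoxymethoxy)-2-tridecyl-4H-chromen-4-one | CCCCCCCCCCCCCc1cc(=O)c2c(OCOC)cc(OCOC)cc2o1
F4 | step 1 | methyl tetradecanoate | CCCCCCCCCCCCCC(=O)OC
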